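**Retrosynthetic overview**
1. The target is a 7-acyl-4,6-dihydroxy-5-prenyl-2-(2-hydroxypropan-2-yl)-2,3-dihydrobenzofuran, (S) at C2; the last disconnection removes three MOM ethers (two phenols, the tertiary alcohol).
2. Key disconnection: the ketone C–C7 bond and the ring bond O1–C7a are made in one flask from an open-chain chloroarene. Ortho-lithiation next to Cl and loss of LiCl give the C7/C7a aryne, the C2 alkoxide adds 5-exo to C7a, and the C7 aryllithium is acylated by the N-methoxy-N-methylamide of 3-(4-methoxyphenyl)propanoic acid.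
3. Enabling feature: the ketone carbon sits on C7, directly beside C7a, which carries the ring oxygen O1; O1 is joined through C2 and C3 to C3a, the other neighbour of C7a. The C6 oxygen on the far side of C7 directs the metalation and holds the aryllithium.
4. The cascade precursor comes from an ortho-chloro aryllithium and a terminal (S)-epoxide made from methyl (S)-glycidate (stereocentre bought, its C–O bond never broken). The arene comes from 5-chlororesorcinol by MOM protection and ortho-metalation/prenylation between the two OMOM groups.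
5. Ring order: the benzene ring is bought with two of its three oxygens (the third arrives with the side chain); the dihydrofuran is the only ring formed, in the key step.

Key step: step 7

Assumption: 5-chlororesorcinol, methyl (S)-glycidate and 3-(4-methoxyphenyl)propanoic acid are taken as commercial; the stereocentre of the target is read as (S) from the SMILES and is carried unchanged from the glycidate.

Step 1
Reactants: 1 5-chlororesorcinol (5-chlorobenzene-1,3-diol)
Product: 2 1-chloro-3,5-bis(methoxymethoxy)benzene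
Conditions: MOMCl (2.5 equiv), i-Pr2NEt (3 equiv), CH2Cl2, 0 °C → rt
Reagents that add atoms: chloromethyl methyl ether (MOMCl), COCCl
Why: Twofold O-alkylation of the phenols (Williamson-type acetal formation) should install the MOM ethers that direct both later metalations and leave together in the last step; the aryl chloride is inert.

Step 2
Reactants: 2 1-chloro-3,5-bis(methoxymethoxy)benzene
Product: 4 5-chloro-1,3-bis(methoxymethoxy)-2-(3-methylbut-2-en-1-yl)benzene, via aryllithium 3 (not isolated)
Conditions: n-BuLi (1.1 equiv), THF, −20 → 0 °C; then prenyl bromide, −78 °C → rt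
Reagents that add atoms: prenyl bromide (1-bromo-3-methylbut-2-ene), CC(C)=CCBr
Why: Directed ortho-metalation should remove the C–H flanked by both OMOM groups under coordination control (n-BuLi does not exchange an aryl chloride, and a lithium para to chlorine cannot eliminate), and the aryllithium is alkylated by SN2 at the primary carbon of prenyl bromide.

Step 3
Reactants: 5 methyl (2S)-oxirane-2-carboxylate (methyl (S)-glycidate)
Product: 7 2-[(2S)-oxiran-2-yl]propan-2-ol, via methyl ketone 6 (not isolated)
Conditions: MeMgCl (2.2 equiv), THF, −78 → −20 °C; then cold H2O (pH 7 buffer)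
Reagents that add atoms: methylmagnesium chloride, C[Mg]Cl
Why: Twofold Grignard addition to the ester carbonyl should outrun opening of the epoxide at low temperature, and since no bond to the stereocentre is broken the (S) configuration is retained (CMe2OH keeps the CIP rank of CO2Me).

Step 4
Reactants: 7 2-[(2S)-oxiran-2-yl]propan-2-ol
Product: 8 (2S)-2-[2-(methoxymethoxy)propan-2-yl]oxirane
Conditions: MOMCl (3 equiv), i-Pr2NEt (4 equiv), CH2Cl2, 0 → 40 °C
Reagents that add atoms: chloromethyl methyl ether (MOMCl), COCCl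
Why: Amine-buffered O-alkylation of the tertiary alcohol should give an acetal that, unlike a silyl ether, cannot migrate to a neighbouring alkoxide later; no free alkoxide is formed, so a Payne rearrangement of the epoxy alcohol is avoided.

Step 5
Reactants: 4 5-chloro-1,3-bis(methoxymethoxy)-2-(3-methylbut-2-en-1-yl)benzene; 8 (2S)-2-[2-(methoxymethoxy)propan-2-yl]oxirane
Product: 10 (2S)-1-[6-chloro-2,4-bis(methoxymethoxy)-3-(3-methylbut-2-en-1-yl)phenyl]-3-(methoxymethoxy)-3-methylbutan-2-ol, via aryllithium 9 (not isolated)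
Conditions: s-BuLi (1.05 equiv), THF, −78 °C; then 8, BF3·OEt2, −78 °C; aq. NaHCO3
Reagents that add atoms: none
Why: Directed ortho-metalation at one of the two equivalent C–H bonds flanked by Cl and OMOM should give an ortho-chloro aryllithium that is stable at −78 °C, and BF3-promoted SN2 opening of the epoxide at its CH2 terminus forms the aryl–CH2 bond without touching the stereocentre, which stays (S).

Step 6
Reactants: 11 3-(4-methoxyphenyl)propanoic acid
Product: 13 N-methoxy-3-(4-methoxyphenyl)-N-methylpropanamide, via acyl imidazolide 12 (not isolated)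
Conditions: CDI, CH2Cl2, rt; then MeNH(OMe)·HCl, rt
Reagents that add atoms: N,O-dimethylhydroxylamine hydrochloride, CNOC.Cl
Why: Amide formation through the acyl imidazolide should give the N-methoxy-N-methylamide, the acyl donor for a Weinreb ketone synthesis.

Step 7
Reactants: 10 (2S)-1-[6-chloro-2,4-bis(methoxymethoxy)-3-(3-methylbut-2-en-1-yl)phenyl]-3-(methoxymethoxy)-3-methylbutan-2-ol; 13 N-methoxy-3-(4-methoxyphenyl)-N-methylpropanamide
Product: 18 1-[(2S)-4,6-bis(methoxymethoxy)-2-[2-(methoxymethoxy)propan-2-yl]-5-(3-methylbut-2-en-1-yl)-2,3-dihydro-1-benzofuran-7-yl]-3-(4-methoxyphenyl)propan-1-one, via dilithio chloroarene 14 (not isolated), via aryne lithium alkoxide 15 (not isolated), via aryllithium 16 (not isolated), via tetrahedral lithium adduct 17 (not isolated)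
Conditions: s-BuLi (2.1 equiv), THF, −78 °C; warm to −10 °C; recool to −78 °C, 13 (1.3 equiv), → 0 °C; then H2O (pH 7 buffer)
Reagents that add atoms: none
Why: Proposed new method: s-BuLi should first form the lithium alkoxide and then remove the only ring hydrogen, acidified by the adjacent chlorine and coordinated by the adjacent OMOM (14); on warming LiCl is lost to give aryne 15, the tethered alkoxide adds to the former C–Cl carbon, and the relocated aryllithium 16, held between the new ring oxygen and OMOM, is acylated by 13 through chelate 17, which releases the ketone only on work-up (Weinreb ketone synthesis). The closest known reaction types are the arynic cyclisation of aryl halides carrying a tethered alkoxide or amide nucleophile, the anionic benzyne cyclisation with electrophilic trapping of the resulting aryllithium, and the acylation of 2,6-dialkoxyaryllithiums by N-methoxy-N-methylamides; new is their combination in one flask on an alkoxide-tethered, fully substituted arene. The dihydrofuran ring closes by a 5-exo-dig attack of oxygen on the in-plane π bond of the aryne (bond O1–C7a). No new stereocentre is formed: the C–O bond of the carbinol carbon is never broken, so C2 keeps the (S) configuration brought in with the glycidate. The step needs site-selective metalation (secured by the single remaining ring C–H between Cl and OMOM), regioselective alkoxide addition (only the five-membered closure onto the carbon next to the side chain is geometrically possible, and it places the carbanion beside the stabilising OMOM), exclusion of a six-membered closure (the tertiary oxygen is capped as a non-migrating MOM acetal) and mono-acylation (amide chelate).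

Step 8
Reactants: 18 1-[(2S)-4,6-bis(methoxymethoxy)-2-[2-(methoxymethoxy)propan-2-yl]-5-(3-methylbut-2-en-1-yl)-2,3-dihydro-1-benzofuran-7-yl]-3-(4-methoxyphenyl)propan-1-one
Product: 19 1-[(2S)-4,6-dihydroxy-2-(2-hydroxypropan-2-yl)-5-(3-methylbut-2-en-1-yl)-2,3-dihydro-1-benzofuran-7-yl]-3-(4-methoxyphenyl)propan-1-one
Conditions: 3 M aq. HCl/MeOH, 40 °C
Reagents that add atoms: none
Why: Acid-catalysed acetal methanolysis should remove the two aryl MOM ethers and the tertiary-alkyl MOM ether as dimethoxymethane under conditions that prenylated phenols and the tertiary carbinol are expected to tolerate; the stereocentre is not involved.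

**Compound list**
1 | 5-chlororesorcinol (5-chlorobenzene-1,3-diol) | Oc1cc(O)cc(Cl)c1 | starting material
2 | 1-chloro-3,5-bis(methoxymethoxy)benzene | COCOc1cc(Cl)cc(OCOC)c1 | intermediate
3 | [4-chloro-2,6-bis(methoxymethoxy)phenyl]lithium (not isolated) | [Li]c1c(OCOC)cc(Cl)cc1OCOC | intermediate
4 | 5-chloro-1,3-bis(methoxymethoxy)-2-(3-methylbut-2-en-1-yl)benzene | COCOc1cc(Cl)cc(OCOC)c1CC=C(C)C | intermediate
5 | methyl (2S)-oxirane-2-carboxylate | COC(=O)[C@@H]1CO1 | starting material
6 | 1-[(2S)-oxiran-2-yl]ethan-1-one (not isolated) | CC(=O)[C@@H]1CO1 | intermediate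
7 | 2-[(2S)-oxiran-2-yl]propan-2-ol | CC(C)(O)[C@@H]1CO1 | intermediate
8 | (2S)-2-[2-(methoxymethoxy)propan-2-yl]oxirane | COCOC(C)(C)[C@@H]1CO1 | intermediate
9 | [6-chloro-2,4-bis(methoxymethoxy)-3-(3-methylbut-2-en-1-yl)phenyl]lithium (not isolated) | [Li]c1c(Cl)cc(OCOC)c(CC=C(C)C)c1OCOC | intermediate
10 | (2S)-1-[6-chloro-2,4-bis(methoxymethoxy)-3-(3-methylbut-2-en-1-yl)phenyl]-3-(methoxymethoxy)-3-methylbutan-2-ol | COCOc1cc(Cl)c(C[C@H](O)C(C)(C)OCOC)c(OCOC)c1CC=C(C)C | intermediate
11 | 3-(4-methoxyphenyl)propanoic acid | COc1ccc(CCC(=O)O)cc1 | starting material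
12 | 1-(1H-imidazol-1-yl)-3-(4-methoxyphenyl)propan-1-one (not isolated) | COc1ccc(CCC(=O)n2ccnc2)cc1 | intermediate
13 | N-methoxy-3-(4-methoxyphenyl)-N-methylpropanamide | COc1ccc(CCC(=O)N(C)OC)cc1 | intermediate
14 | lithium (2S)-1-[6-chloro-5-lithio-2,4-bis(methoxymethoxy)-3-(3-methylbut-2-en-1-yl)phenyl]-3-(methoxymethoxy)-3-methylbutan-2-olate (not isolated) | [Li]c1c(Cl)c(C[C@H](O[Li])C(C)(C)OCOC)c(OCOC)c(CC=C(C)C)c1OCOC | intermediate
15 | lithium (2S)-1-[5,6-didehydro-2,4-bis(methoxymethoxy)-3-(3-methylbut-2-en-1-yl)phenyl]-3-(methoxymethoxy)-3-methylbutan-2-olate, the aryne (not isolated) | COCOC1=C(CC=C(C)C)C(OCOC)=C(C[C@H](O[Li])C(C)(C)OCOC)C#C1 | intermediate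
16 | [(2S)-4,6-bis(methoxymethoxy)-2-[2-(methoxymethoxy)propan-2-yl]-5-(3-methylbut-2-en-1-yl)-2,3-dihydro-1-benzofuran-7-yl]lithium (not isolated) | [Li]c1c(OCOC)c(CC=C(C)C)c(OCOC)c2c1O[C@H](C(C)(C)OCOC)C2 | intermediate
17 | lithium 1-[(2S)-4,6-bis(methoxymethoxy)-2-[2-(methoxymethoxy)propan-2-yl]-5-(3-methylbut-2-en-1-yl)-2,3-dihydro-1-benzofuran-7-yl]-1-[methoxy(methyl)amino]-3-(4-methoxyphenyl)propan-1-olate, configuration at the new carbinol carbon not defined (not isolated) | COc1ccc(CCC(O[Li])(N(C)OC)c2c(OCOC)c(CC=C(C)C)c(OCOC)c3c2O[C@H](C(C)(C)OCOC)C3)cc1 | intermediate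
18 | 1-[(2S)-4,6-bis(methoxymethoxy)-2-[2-(methoxymethoxy)propan-2-yl]-5-(3-methylbut-2-en-1-yl)-2,3-dihydro-1-benzofuran-7-yl]-3-(4-methoxyphenyl)propan-1-one | COc1ccc(CCC(=O)c2c(OCOC)c(CC=C(C)C)c(OCOC)c3c2O[C@H](C(C)(C)OCOC)C3)cc1 | intermediate
19 | 1-[(2S)-4,6-dihydroxy-2-(2-hydroxypropan-2-yl)-5-(3-methylbut-2-en-1-yl)-2,3-dihydro-1-benzofuran-7-yl]-3-(4-methoxyphenyl)propan-1-one | COc1ccc(CCC(=O)c2c(O)c(CC=C(C)C)c(O)c3c2O[C@H](C(C)(C)O)C3)cc1 | target

Total step count: 8
Longest linear sequence: 5 steps (1 → 2 → 5 → 7 → 8; the branch 3 → 4 → 5 → 7 → 8 is equally long)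

**Steps most likely to fail**

Step 7 (Proposed new method). The aryne may be captured intermolecularly by an aryllithium or by residual butyllithium before the aggregated lithium alkoxide closes the ring, and the hindered aryllithium may deprotonate the amide instead of adding to it. The fallback uses known chemistry and sets out from 10. A palladium-catalysed intramolecular aryl ether formation (Buchwald–Hartwig-type C–O coupling of the secondary alcohol with the aryl chloride; Pd(OAc)2, bulky biaryl di-tert-butylphosphine, Cs2CO3, toluene, 80 °C) should give (2S)-4,6-bis(methoxymethoxy)-2-[2-(methoxymethoxy)propan-2-yl]-5-(3-methylbut-2-en-1-yl)-2,3-dihydro-1-benzofuran F1 without touching the stereocentre. Its only ring C–H, between O1 and OMOM, is then lithiated with n-BuLi (THF, 0 °C) to the same aryllithium 16, which is acylated with 13 through 17, and the route is rejoined at 18.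

Step 5. The ortho-chloro aryllithium may lose LiCl prematurely, may be tied up as a borate by BF3, or the BF3-activated epoxide may be attacked by its own MOM acetal oxygen; metalation at the benzylic prenyl CH2 is a further risk. The fallback sets out from 4 (through 9) and builds the side chain in two stages:
- Transmetalation of 9 with MgBr2·OEt2 and CuI-catalysed opening of methyl (S)-glycidate 5 at its CH2 terminus (−40 → −10 °C) should give methyl (2S)-3-[6-chloro-2,4-bis(methoxymethoxy)-3-(3-methylbut-2-en-1-yl)phenyl]-2-hydroxypropanoate F2.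
- Excess MeMgCl converts the ester into (2S)-1-[6-chloro-2,4-bis(methoxymethoxy)-3-(3-methylbut-2-en-1-yl)phenyl]-3-methylbutane-2,3-diol F3.
- TESCl/imidazole silylates only the secondary hydroxyl, giving (3S)-4-[6-chloro-2,4-bis(methoxymethoxy)-3-(3-methylbut-2-en-1-yl)phenyl]-2-methyl-3-(triethylsilyloxy)butan-2-ol F4.
- MOMCl/i-Pr2NEt caps the tertiary hydroxyl, giving (2S)-1-[6-chloro-2,4-bis(methoxymethoxy)-3-(3-methylbut-2-en-1-yl)phenyl]-3-(methoxymethoxy)-3-methyl-2-(triethylsilyloxy)butane F5.
- TBAF (THF, 0 °C) removes the silyl group and the route is rejoined at 10.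

Step 8. Under acid the prenyl group may cyclise onto a flanking phenol (chroman formation), and the tertiary MOM ether may cleave only under conditions harsh enough to ionise the tertiary carbinol. The fallback moves the prenyl group to the end and sets out from 2:
- Step 2 run with allyl bromide should give 5-chloro-1,3-bis(methoxymethoxy)-2-(prop-2-en-1-yl)benzene F6.
- The chemistry of steps 5 and 7 then gives (2S)-1-[6-chloro-2,4-bis(methoxymethoxy)-3-(prop-2-en-1-yl)phenyl]-3-(methoxymethoxy)-3-methylbutan-2-ol F7 and 1-[(2S)-4,6-bis(methoxymethoxy)-2-[2-(methoxymethoxy)propan-2-yl]-5-(prop-2-en-1-yl)-2,3-dihydro-1-benzofuran-7-yl]-3-(4-methoxyphenyl)propan-1-one F8.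
- Acidic methanolysis, to which the terminal allyl group is inert, gives 1-[(2S)-4,6-dihydroxy-2-(2-hydroxypropan-2-yl)-5-(prop-2-en-1-yl)-2,3-dihydro-1-benzofuran-7-yl]-3-(4-methoxyphenyl)propan-1-one F9.
- Olefin cross-metathesis with 2-methylbut-2-ene (second-generation ruthenium carbene catalyst, CH2Cl2, 40 °C) turns the allyl into the prenyl group under neutral conditions and arrives at 19.

**Further compounds**
F1 | step 7 | (2S)-4,6-bis(methoxymethoxy)-2-[2-(methoxymethoxy)propan-2-yl]-5-(3-methylbut-2-en-1-yl)-2,3-dihydro-1-benzofuran | c1c(OCOC)c(CC=C(C)C)c(OCOC)c2c1O[C@H](C(C)(C)OCOC)C2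
F2 | step 5 | methyl (2S)-3-[6-chloro-2,4-bis(methoxymethoxy)-3-(3-methylbut-2-en-1-yl)phenyl]-2-hydroxypropanoate | COC(=O)[C@@H](O)Cc1c(Cl)cc(OCOC)c(CC=C(C)C)c1OCOC
F3 | step 5 | (2S)-1-[6-chloro-2,4-bis(methoxymethoxy)-3-(3-methylbut-2-en-1-yl)phenyl]-3-methylbutane-2,3-diol | CC(C)(O)[C@@H](O)Cc1c(Cl)cc(OCOC)c(CC=C(C)C)c1OCOC
F4 | step 5 | (3S)-4-[6-chloro-2,4-bis(methoxymethoxy)-3-(3-methylbut-2-en-1-yl)phenyl]-2-methyl-3-(triethylsilyloxy)butan-2-ol | CC(C)(O)[C@@H](O[Si](CC)(CC)CC)Cc1c(Cl)cc(OCOC)c(CC=C(C)C)c1OCOC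
F5 | step 5 | (2S)-1-[6-chloro-2,4-bis(methoxymethoxy)-3-(3-methylbut-2-en-1-yl)phenyl]-3-(methoxymethoxy)-3-methyl-2-(triethylsilyloxy)butane | COCOC(C)(C)[C@@H](O[Si](CC)(CC)CC)Cc1c(Cl)cc(OCOC)c(CC=C(C)C)c1OCOC
F6 | step 8 | 5-chloro-1,3-bis(methoxymethoxy)-2-(prop-2-en-1-yl)benzene | COCOc1cc(Cl)cc(OCOC)c1CC=C
F7 | step 8 | (2S)-1-[6-chloro-2,4-bis(methoxymethoxy)-3-(prop-2-en-1-yl)phenyl]-3-(methoxymethoxy)-3-methylbutan-2-ol | COCOc1cc(Cl)c(C[C@H](O)C(C)(C)OCOC)c(OCOC)c1CC=C
F8 | step 8 | 1-[(2S)-4,6-bis(methoxymethoxy)-2-[2-(methoxymethoxy)propan-2-yl]-5-(prop-2-en-1-yl)-2,3-dihydro-1-benzofuran-7-yl]-3-(4-methoxyphenyl)propan-1-one | COc1ccc(CCC(=O)c2c(OCOC)c(CC=C)c(OCOC)c3c2O[C@H](C(C)(C)OCOC)C3)cc1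
F9 | step 8 | 1-[(2S)-4,6-dihydroxy-2-(2-hydroxypropan-2-yl)-5-(prop-2-en-1-yl)-2,3-dihydro-1-benzofuran-7-yl]-3-(4-methoxyphenyl)propan-1-one | COc1ccc(CCC(=O)c2c(O)c(CC=C)c(O)c3c2O[C@H](C(C)(C)O)C3)cc1
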